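**Retrosynthetic overview**

- The route rests on the C5/C4a/C8a pyrogallol array of ring A. O4 is its central oxygen and carries C3 (methyl). O1 and the C5 oxygen are the two outer oxygens and stay equivalent until the dioxane ring (ring B) closes. The C3 methyl is carried as an exocyclic methylene.
- Target ⇐ aryl silyl ether ⇐ C7 aldehyde (E-propenyl by Julia–Kocienski olefination) ⇐ C7 methyl ester, the carbon that methyl gallate already holds.
- C3 stereocentre ⇐ hydrogen-atom-transfer hydrogenation of the 3-methylene group, trans to the C2 aryl group. C5–OMe ⇐ methylation of the one phenol left after ring closure.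
- Ring B, the only ring formed, ⇐ methyl gallate + racemic aryl propargylic methyl carbonate. One palladium/BINAP cascade makes O4–C3 and then O1–C2 and sets C2.
- Carbonate ⇐ syringaldehyde by silylation, ethynyl Grignard addition and carbonate formation. Rings A and C are bought.

Key step: step 4

Assumption: the sense of induction of BINAP with an aryl-substituted carbonate cannot be predicted with confidence; the ligand enantiomer is taken to be the one that delivers the (2R) product and is identified from the first run.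

**Route**

Step 1
Reactants: 1 syringaldehyde
Product: 2 3,5-dimethoxy-4-(triisopropylsilyloxy)benzaldehyde
Conditions: TIPSCl, imidazole, DMAP (cat.), DMF, 23–40 °C
Reagents that add atoms: triisopropylsilyl chloride, CC(C)[Si](Cl)(C(C)C)C(C)C
Why: O-silylation of a phenol with an imidazole-activated silyl chloride; the bulky silyl ether flanked by two methoxy groups should then survive the Grignard reagent, carbonate base, hydride and amide base used later.

Step 2
Reactants: 2 3,5-dimethoxy-4-(triisopropylsilyloxy)benzaldehyde; 3 ethynylmagnesium bromide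
Product: 4 racemic 1-[3,5-dimethoxy-4-(triisopropylsilyloxy)phenyl]prop-2-yn-1-ol
Conditions: THF, 0 °C to 23 °C; sat. aq. NH4Cl
Reagents that add atoms: none
Why: Grignard 1,2-addition of an alkynyl nucleophile to an aryl aldehyde; the racemic carbinol is acceptable because its configuration is erased on ionisation in step 4.

Step 3
Reactants: 4 racemic 1-[3,5-dimethoxy-4-(triisopropylsilyloxy)phenyl]prop-2-yn-1-ol
Product: 5 racemic methyl 1-[3,5-dimethoxy-4-(triisopropylsilyloxy)phenyl]prop-2-ynyl carbonate
Conditions: ClCO2Me, pyridine, DMAP (cat.), CH2Cl2, 0 °C; chromatography on Et3N-deactivated silica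
Reagents that add atoms: methyl chloroformate, COC(=O)Cl
Why: O-acylation of a secondary alcohol with a chloroformate under pyridine catalysis, kept cold and base-buffered because the electron-rich benzylic propargylic position ionises easily.

Step 4
Reactants: 5 racemic methyl 1-[3,5-dimethoxy-4-(triisopropylsilyloxy)phenyl]prop-2-ynyl carbonate; 6 methyl gallate (2 equiv)
Product: 7 methyl (2R)-2-[3,5-dimethoxy-4-(triisopropylsilyloxy)phenyl]-5-hydroxy-3-methylene-2,3-dihydro-1,4-benzodioxine-7-carboxylate
Conditions: Pd2(dba)3·CHCl3 (zerovalent palladium, 2.5 mol %), BINAP (6 mol %, enantiomer that gives 2R), degassed THF, 23 °C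
Reagents that add atoms: none
Why: Zerovalent palladium ionises 5 with loss of CO2 to a cationic allenyl/propargyl complex of divalent palladium, and the methoxide set free deprotonates the most acidic hydroxyl of 6 (para to the ester); this phenoxide adds to the central carbon (O4–C3), and protonation at the former alkyne terminus turns the palladacyclobutene into a 2-aryloxy η3-allyl complex. A flanking hydroxyl then attacks the aryl-bearing allyl terminus in a 6-exo closure of ring B (O1–C2), leaving C3 as the exocyclic methylene; all intermediates stay bound to palladium. The closest known reaction type is the palladium/BINAP-catalysed asymmetric annulation of benzene-1,2-diols with secondary propargylic carbonates to 3-substituted 2-alkylidene-1,4-benzodioxanes. C2 is set by the chiral bisphosphine: the two allyl faces exchange by η3–η1–η3 slippage through the unsubstituted CH2 terminus faster than the ring closes, so both enantiomers of 5 should converge on (2R). The step needs closure at the benzylic and not the CH2 terminus, which the cation-stabilising 4-silyloxy-3,5-dimethoxyphenyl group and the ligand should secure, and first attack by O4 and not an outer oxygen, which the higher acidity of the 4-hydroxyl should secure. The mirror symmetry of 6 makes the two possible ring-closing oxygens identical, and the excess of 6 should keep the remaining 5-hydroxyl of 7 from reacting with a second allenyl complex.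

Step 5
Reactants: 7 methyl (2R)-2-[3,5-dimethoxy-4-(triisopropylsilyloxy)phenyl]-5-hydroxy-3-methylene-2,3-dihydro-1,4-benzodioxine-7-carboxylate
Product: 8 methyl (2R)-2-[3,5-dimethoxy-4-(triisopropylsilyloxy)phenyl]-5-methoxy-3-methylene-2,3-dihydro-1,4-benzodioxine-7-carboxylate
Conditions: MeI, K2CO3, acetone, 23 °C
Reagents that add atoms: iodomethane, CI
Why: Williamson methylation of the single free phenol under mild carbonate base, which should leave the hindered aryl silyl ether, the enol ether and C2 untouched and removes the phenol before the radical step.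

Step 6
Reactants: 8 methyl (2R)-2-[3,5-dimethoxy-4-(triisopropylsilyloxy)phenyl]-5-methoxy-3-methylene-2,3-dihydro-1,4-benzodioxine-7-carboxylate
Product: 9 methyl (2R,3R)-2-[3,5-dimethoxy-4-(triisopropylsilyloxy)phenyl]-5-methoxy-3-methyl-2,3-dihydro-1,4-benzodioxine-7-carboxylate (2,3-trans)
Conditions: Mn(dpm)3 (trivalent manganese, 10 mol %), PhSiH3, t-BuOOH, i-PrOH, 23 °C
Reagents that add atoms: none
Why: Metal-hydride hydrogen-atom-transfer hydrogenation: the Mn–H species gives a hydrogen atom to the CH2 terminus, and the tertiary α-oxygenated C3 radical, in the half-chair with the C2 aryl group pseudoequatorial, should take the second hydrogen along the pseudoaxial trajectory, so that the methyl group ends equatorial and trans to the aryl group (3R), whereas surface hydrogenation would add anti to the aryl group and give cis.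

Step 7
Reactants: 9 methyl (2R,3R)-2-[3,5-dimethoxy-4-(triisopropylsilyloxy)phenyl]-5-methoxy-3-methyl-2,3-dihydro-1,4-benzodioxine-7-carboxylate
Product: 10 [(2R,3R)-2-[3,5-dimethoxy-4-(triisopropylsilyloxy)phenyl]-5-methoxy-3-methyl-2,3-dihydro-1,4-benzodioxin-7-yl]methanol
Conditions: i-Bu2AlH (2.5 equiv), CH2Cl2, −78 °C to 0 °C; aq. Rochelle salt
Reagents that add atoms: none
Why: Hydride reduction of an aryl ester to the benzylic alcohol, under which aryl ethers, the silyl ether and both stereocentres are inert.

Step 8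
Reactants: 10 [(2R,3R)-2-[3,5-dimethoxy-4-(triisopropylsilyloxy)phenyl]-5-methoxy-3-methyl-2,3-dihydro-1,4-benzodioxin-7-yl]methanol
Product: 11 (2R,3R)-2-[3,5-dimethoxy-4-(triisopropylsilyloxy)phenyl]-5-methoxy-3-methyl-2,3-dihydro-1,4-benzodioxine-7-carbaldehyde
Conditions: MnO2 (activated, excess), CH2Cl2, 23 °C
Reagents that add atoms: none
Why: Selective MnO2 oxidation of an electron-rich benzylic alcohol to the aldehyde without over-oxidation and without touching the C2 benzylic ether.

Step 9
Reactants: 11 (2R,3R)-2-[3,5-dimethoxy-4-(triisopropylsilyloxy)phenyl]-5-methoxy-3-methyl-2,3-dihydro-1,4-benzodioxine-7-carbaldehyde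
Product: 12 (2R,3R)-2-[3,5-dimethoxy-4-(triisopropylsilyloxy)phenyl]-5-methoxy-3-methyl-7-[(E)-prop-1-enyl]-2,3-dihydro-1,4-benzodioxine
Conditions: 5-(ethylsulfonyl)-1-phenyl-1H-tetrazole, KN(SiMe3)2, DME, −60 °C to 23 °C
Reagents that add atoms: 5-(ethylsulfonyl)-1-phenyl-1H-tetrazole, CCS(=O)(=O)c1nnnn1-c1ccccc1
Why: Julia–Kocienski olefination, in which addition of the sulfonyl anion, Smiles rearrangement and anti elimination of SO2 and tetrazolate should favour the E alkene with an aryl aldehyde and a potassium counter-ion in DME.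

Step 10
Reactants: 12 (2R,3R)-2-[3,5-dimethoxy-4-(triisopropylsilyloxy)phenyl]-5-methoxy-3-methyl-7-[(E)-prop-1-enyl]-2,3-dihydro-1,4-benzodioxine
Product: 13 4-[(2R,3R)-5-methoxy-3-methyl-7-[(E)-prop-1-enyl]-2,3-dihydro-1,4-benzodioxin-2-yl]-2,6-dimethoxyphenol (target)
Conditions: Bu4NF, AcOH (1:1), THF, 0 °C
Reagents that add atoms: none
Why: Fluoride cleavage of an aryl silyl ether, buffered with acetic acid and kept cold so that the freed p-hydroxyphenyl group is not held as a phenoxide that could open the C2–O1 bond through a quinone methide.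

**Compound list**

1 | syringaldehyde (4-hydroxy-3,5-dimethoxybenzaldehyde) | O=Cc1cc(OC)c(O)c(OC)c1 | starting material
2 | 3,5-dimethoxy-4-(triisopropylsilyloxy)benzaldehyde | O=Cc1cc(OC)c(O[Si](C(C)C)(C(C)C)C(C)C)c(OC)c1 | intermediate
3 | ethynylmagnesium bromide | C#C[Mg]Br | starting material
4 | racemic 1-[3,5-dimethoxy-4-(triisopropylsilyloxy)phenyl]prop-2-yn-1-ol | C#CC(O)c1cc(OC)c(O[Si](C(C)C)(C(C)C)C(C)C)c(OC)c1 | intermediate
5 | racemic methyl 1-[3,5-dimethoxy-4-(triisopropylsilyloxy)phenyl]prop-2-ynyl carbonate | C#CC(OC(=O)OC)c1cc(OC)c(O[Si](C(C)C)(C(C)C)C(C)C)c(OC)c1 | intermediate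
6 | methyl gallate (methyl 3,4,5-trihydroxybenzoate) | COC(=O)c1cc(O)c(O)c(O)c1 | starting material
7 | methyl (2R)-2-[3,5-dimethoxy-4-(triisopropylsilyloxy)phenyl]-5-hydroxy-3-methylene-2,3-dihydro-1,4-benzodioxine-7-carboxylate | COC(=O)c1cc(O)c2c(c1)O[C@H](c1cc(OC)c(O[Si](C(C)C)(C(C)C)C(C)C)c(OC)c1)C(=C)O2 | intermediate
8 | methyl (2R)-2-[3,5-dimethoxy-4-(triisopropylsilyloxy)phenyl]-5-methoxy-3-methylene-2,3-dihydro-1,4-benzodioxine-7-carboxylate | COC(=O)c1cc(OC)c2c(c1)O[C@H](c1cc(OC)c(O[Si](C(C)C)(C(C)C)C(C)C)c(OC)c1)C(=C)O2 | intermediate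
9 | methyl (2R,3R)-2-[3,5-dimethoxy-4-(triisopropylsilyloxy)phenyl]-5-methoxy-3-methyl-2,3-dihydro-1,4-benzodioxine-7-carboxylate | COC(=O)c1cc(OC)c2c(c1)O[C@H](c1cc(OC)c(O[Si](C(C)C)(C(C)C)C(C)C)c(OC)c1)[C@@H](C)O2 | intermediate
10 | [(2R,3R)-2-[3,5-dimethoxy-4-(triisopropylsilyloxy)phenyl]-5-methoxy-3-methyl-2,3-dihydro-1,4-benzodioxin-7-yl]methanol | OCc1cc(OC)c2c(c1)O[C@H](c1cc(OC)c(O[Si](C(C)C)(C(C)C)C(C)C)c(OC)c1)[C@@H](C)O2 | intermediate
11 | (2R,3R)-2-[3,5-dimethoxy-4-(triisopropylsilyloxy)phenyl]-5-methoxy-3-methyl-2,3-dihydro-1,4-benzodioxine-7-carbaldehyde | O=Cc1cc(OC)c2c(c1)O[C@H](c1cc(OC)c(O[Si](C(C)C)(C(C)C)C(C)C)c(OC)c1)[C@@H](C)O2 | intermediate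
12 | (2R,3R)-2-[3,5-dimethoxy-4-(triisopropylsilyloxy)phenyl]-5-methoxy-3-methyl-7-[(E)-prop-1-enyl]-2,3-dihydro-1,4-benzodioxine | C/C=C/c1cc(OC)c2c(c1)O[C@H](c1cc(OC)c(O[Si](C(C)C)(C(C)C)C(C)C)c(OC)c1)[C@@H](C)O2 | intermediate
13 | 4-[(2R,3R)-5-methoxy-3-methyl-7-[(E)-prop-1-enyl]-2,3-dihydro-1,4-benzodioxin-2-yl]-2,6-dimethoxyphenol | C/C=C/c1cc(OC)c2c(c1)O[C@H](c1cc(OC)c(O)c(OC)c1)[C@@H](C)O2 | target

**Step count**

Total step count: 10. Longest linear sequence: 10 steps (1 to 13); 3 and 6 are used as bought.

**Steps most likely to fail**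

Step 4. The cascade may lose enantiocontrol if the allyl faces exchange more slowly than the ring closes. It may also close at the CH2 terminus, start at an outer oxygen, propargylate the remaining phenol, or move the exocyclic alkene into the ring, which would erase C2. The fallback sets out from 5 and 6 and returns at 7; it splits the cascade into two separately controlled C–O bond formations.
- Selective 4-O-allylation of 6 (allyl bromide, KHCO3, DMF) gives methyl 4-(allyloxy)-3,5-dihydroxybenzoate F1, whose two free hydroxyls are equivalent.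
- Copper-catalysed enantioselective propargylic etherification of 5 with F1 ((CuOTf)2·C6H6, monovalent copper, chiral pybox ligand, i-Pr2NEt, THF, −20 °C) forms O1–C2 through attack on the benzylic carbon of a copper allenylidene. It gives the (S)-propargyl aryl ether F2; (S) there is the same spatial arrangement as (2R) in 7, because ethynyl ranks below aryl.
- Pd(PPh3)4 (zerovalent palladium) with morpholine removes the allyl group to give the catechol F3.
- 6-exo-dig addition of the freed 4-hydroxyl to the alkyne (Cs2CO3, MeCN, 50 °C) forms O4–C3 and gives 7.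

Step 6. The second hydrogen may reach the C3 radical from the face anti to the aryl group and give the cis isomer. The radical may also open ring B by β-scission of the C2–O1 bond, or reversible hydrogen-atom transfer may move the alkene into the ring. The fallback sets out from 5 and 6 and returns at 9; it reverses the facial demand and lets thermodynamics set C2.
- Step 4 run with the antipodal BINAP gives the (2S) enantiomer F4, and methylation as in step 5 gives F5.
- Surface hydrogenation (H2, Rh/Al2O3, EtOAc) adds from the face opposite the aryl group and gives the cis (2S,3R) ester F6, in which C3 is already correct.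
- BF3·OEt2 in CH2Cl2 at −20 °C should then ionise the C2–O1 bond reversibly to the p-silyloxybenzyl cation, which recloses to the more stable trans isomer 9. Any cis material left is removed by chromatography.

Step 9. The olefination may give an E/Z mixture if the anti and syn adducts form without selectivity, and the base may damage the aldehyde. The fallback sets out from 11 and returns at 12.
- Wittig reaction with ethylidenetriphenylphosphorane (EtPPh3Br, KN(SiMe3)2, THF, −78 °C) should give mainly the (Z)-propenyl compound F7.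
- Catalytic PdCl2(MeCN)2 (divalent palladium) in CH2Cl2 then equilibrates the alkene to the conjugated E isomer 12.

**Further compounds**

F1 | step 4 | methyl 4-(allyloxy)-3,5-dihydroxybenzoate | COC(=O)c1cc(O)c(OCC=C)c(O)c1
F2 | step 4 | methyl 4-(allyloxy)-3-hydroxy-5-{(1S)-1-[3,5-dimethoxy-4-(triisopropylsilyloxy)phenyl]prop-2-ynyloxy}benzoate | COC(=O)c1cc(O)c(OCC=C)c(c1)O[C@H](c1cc(OC)c(O[Si](C(C)C)(C(C)C)C(C)C)c(OC)c1)C#C
F3 | step 4 | methyl 3,4-dihydroxy-5-{(1S)-1-[3,5-dimethoxy-4-(triisopropylsilyloxy)phenyl]prop-2-ynyloxy}benzoate | COC(=O)c1cc(O)c(O)c(c1)O[C@H](c1cc(OC)c(O[Si](C(C)C)(C(C)C)C(C)C)c(OC)c1)C#C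
F4 | step 6 | methyl (2S)-2-[3,5-dimethoxy-4-(triisopropylsilyloxy)phenyl]-5-hydroxy-3-methylene-2,3-dihydro-1,4-benzodioxine-7-carboxylate | COC(=O)c1cc(O)c2c(c1)O[C@@H](c1cc(OC)c(O[Si](C(C)C)(C(C)C)C(C)C)c(OC)c1)C(=C)O2
F5 | step 6 | methyl (2S)-2-[3,5-dimethoxy-4-(triisopropylsilyloxy)phenyl]-5-methoxy-3-methylene-2,3-dihydro-1,4-benzodioxine-7-carboxylate | COC(=O)c1cc(OC)c2c(c1)O[C@@H](c1cc(OC)c(O[Si](C(C)C)(C(C)C)C(C)C)c(OC)c1)C(=C)O2
F6 | step 6 | methyl (2S,3R)-2-[3,5-dimethoxy-4-(triisopropylsilyloxy)phenyl]-5-methoxy-3-methyl-2,3-dihydro-1,4-benzodioxine-7-carboxylate (2,3-cis) | COC(=O)c1cc(OC)c2c(c1)O[C@@H](c1cc(OC)c(O[Si](C(C)C)(C(C)C)C(C)C)c(OC)c1)[C@@H](C)O2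
F7 | step 9 | (2R,3R)-2-[3,5-dimethoxy-4-(triisopropylsilyloxy)phenyl]-5-methoxy-3-methyl-7-[(Z)-prop-1-enyl]-2,3-dihydro-1,4-benzodioxine | C/C=C\c1cc(OC)c2c(c1)O[C@H](c1cc(OC)c(O[Si](C(C)C)(C(C)C)C(C)C)c(OC)c1)[C@@H](C)O2
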